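**Retrosynthetic overview**
- The γ-lactone comes last, by Baeyer–Villiger ring expansion of an α-quaternary β-hydroxy cyclobutanone (C–O bond formed with retention).
- The cyclobutanone comes from a hydroxyl-directed asymmetric epoxidation / semipinacol 1,2-shift of a (Z)-1-alkenylcyclopropanol; this one event builds the four-membered ring and both stereocentres next to the lactone.
- The cyclopropanol comes from a (Z)-alkenyl iodide and a cyclopropanone hemiacetal; the tertiary allylic alcohol comes from catalytic asymmetric addition of an (E)-alkenylzinc to a methyl ketone.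
- The iodo ketone comes from a C4 propargylic alcohol (trans-hydroalumination/iodination) and a 1,3-diketone; the furyl enyne comes from a furylmethyl Grignard reagent, a vinyl epoxide (SN2′) and an ethynyl Grignard reagent.
- Ring order: furan (bought), then cyclopropane (step 8), cyclobutanone (step 9), γ-lactone (step 10).

Assumption: the absolute sense of induction of the chiral ligands in steps 7 and 9 is taken by analogy, so in each case the ligand antipode that gives the stated configuration is the one used; all starting materials are taken as catalogue items.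

**Step 1**
Reactants: 1 3-(chloromethyl)furan; 2 2-methyl-2-vinyloxirane
Product: 4 (2E)-5-(furan-3-yl)-2-methylpent-2-en-1-ol, via furylmethyl Grignard reagent 3 (not isolated)
Conditions: Mg, THF, 0 °C; then 2, CuI (5 mol %), THF, −30 → 0 °C; aq NH4Cl
Reagents that add atoms: none
Why: Copper-catalysed SN2′ opening of the vinyl epoxide by the Grignard reagent (allylic substitution) gives the primary allylic alcohol with the (E)-trisubstituted alkene as major isomer (about 9:1), the minor (Z)-isomer being removed by chromatography.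

**Step 2**
Reactants: 4 (2E)-5-(furan-3-yl)-2-methylpent-2-en-1-ol
Product: 5 3-[(3E)-5-bromo-4-methylpent-3-en-1-yl]furan
Conditions: PBr3 (0.4 eq), pyridine (cat.), Et2O, −20 °C
Reagents that add atoms: phosphorus tribromide, BrP(Br)Br
Why: SN2 bromination of the primary allylic alcohol through its phosphite ester at low temperature leaves the alkene geometry and the furan untouched.

**Step 3**
Reactants: 5 3-[(3E)-5-bromo-4-methylpent-3-en-1-yl]furan; 6 ethynylmagnesium bromide
Product: 7 3-[(3E)-4-methylhept-3-en-6-yn-1-yl]furan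
Conditions: 6 (3 eq), CuBr·SMe2 (10 mol %), THF, 0 °C → rt
Reagents that add atoms: none
Why: Copper-catalysed coupling of the alkynyl Grignard reagent at the primary allylic carbon (SN2-type allylic alkynylation) gives the skipped enyne with the (E)-alkene retained, and excess Grignard reagent suppresses double allylation.

**Step 4**
Reactants: 8 but-2-yn-1-ol
Product: 10 (2Z)-3-iodobut-2-en-1-ol, via cyclic alkenylalanate 9 (not isolated)
Conditions: Red-Al (1.2 eq), Et2O, 0 °C → rt; then I2 (1.3 eq), THF, −78 → 0 °C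
Reagents that add atoms: iodine, II
Why: Hydroxyl-directed trans-hydroalumination of the propargylic alcohol puts aluminium on C-3 cis to the CH2O group, and iodinolysis of the C–Al bond with retention gives the (Z)-vinyl iodide.

**Step 5**
Reactants: 10 (2Z)-3-iodobut-2-en-1-ol
Product: 11 (2Z)-1-bromo-3-iodobut-2-ene
Conditions: PBr3 (0.4 eq), Et2O, 0 °C
Reagents that add atoms: phosphorus tribromide, BrP(Br)Br
Why: SN2 bromination of the primary allylic alcohol with PBr3 does not touch the vinyl iodide or its geometry.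

**Step 6**
Reactants: 11 (2Z)-1-bromo-3-iodobut-2-ene; 12 pentane-2,4-dione
Product: 14 (5Z)-6-iodohept-5-en-2-one, via alkylated diketone 13 (not isolated)
Conditions: K2CO3 (1.2 eq), EtOH, reflux, 16 h
Reagents that add atoms: none
Why: C-alkylation of the diketone enolate by the allylic bromide is followed in the same pot by retro-Claisen deacetylation in ethanol (acetoacetic-type methyl ketone synthesis), and the vinyl iodide is inert to carbonate.

**Step 7**
Reactants: 7 3-[(3E)-4-methylhept-3-en-6-yn-1-yl]furan; 14 (5Z)-6-iodohept-5-en-2-one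
Product: 17 (2Z,6S,7E,10E)-13-(furan-3-yl)-2-iodo-6,10-dimethyltrideca-2,7,10-trien-6-ol, via alkenylzirconocene chloride 15 (not isolated), via alkenylmethylzinc 16 (not isolated)
Conditions: 7 (1.5 eq), Cp2Zr(H)Cl, CH2Cl2, rt; Me2Zn, toluene, −78 °C; then 14, Ti(OiPr)4 (1.2 eq), trans-cyclohexane-1,2-diamine bis(hydroxycamphorsulfonamide) ligand (10 mol %), toluene, 0 °C → rt
Reagents that add atoms: none
Why: syn-Hydrozirconation of the terminal alkyne fixes the (E)-alkenyl metal, and after Zr-to-Zn transmetalation the Ti/bis(sulfonamide)-diol-catalysed asymmetric alkenylzinc addition to the Re face of the methyl ketone (catalytic asymmetric vinylation of ketones) sets the (S)-tertiary allylic alcohol while vinyl iodide, furan and skipped diene stay inert.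

**Step 8**
Reactants: 17 (2Z,6S,7E,10E)-13-(furan-3-yl)-2-iodo-6,10-dimethyltrideca-2,7,10-trien-6-ol; 18 1-ethoxycyclopropan-1-ol
Product: 23 1-[(2Z,6S,7E,10E)-13-(furan-3-yl)-6,10-dimethyl-6-[(trimethylsilyl)oxy]trideca-2,7,10-trien-2-yl]cyclopropan-1-ol, via silyl ether 19 (not isolated), via alkenyllithium 20 (not isolated), via magnesium hemiacetal salt 21 (not isolated), via cyclopropanone 22 (not isolated)
Conditions: MeLi (1.0 eq), THF, −78 °C; TMSCl (1.0 eq), −78 → 0 °C; t-BuLi (2.1 eq), −78 °C; then 18/EtMgBr (3 eq each, premixed in THF at 0 °C), −78 °C → rt → 40 °C; aq NH4Cl; chromatography on Et3N-deactivated silica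
Reagents that add atoms: chlorotrimethylsilane, C[Si](C)(C)Cl
Why: The lithium alkoxide is silylated in the flask (the TMS ether later blocks tetrahydrofuran formation and a second directing group), iodine–lithium exchange proceeds with retention of alkene geometry, and the alkenyl metal adds to cyclopropanone released from the magnesium hemiacetal salt (1,2-addition to a cyclopropanone equivalent) to give the (Z)-1-alkenylcyclopropanol.

**Step 9**
Reactants: 23 1-[(2Z,6S,7E,10E)-13-(furan-3-yl)-6,10-dimethyl-6-[(trimethylsilyl)oxy]trideca-2,7,10-trien-2-yl]cyclopropan-1-ol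
Product: 25 (2S)-2-[(1R,4S,5E,8E)-11-(furan-3-yl)-1-hydroxy-4,8-dimethyl-4-[(trimethylsilyl)oxy]undeca-5,8-dien-1-yl]-2-methylcyclobutan-1-one, via epoxide 24 (not isolated)
Conditions: Hf(OtBu)4 (10 mol %), C2-symmetric trans-cyclohexane-1,2-diamine bis-hydroxamic acid ligand (12 mol %), cumene hydroperoxide (1.2 eq), 4 Å MS, toluene, 0 °C
Reagents that add atoms: cumene hydroperoxide, CC(C)(OO)c1ccccc1
Why: Proposed new method: hydroxyl-directed Hf(IV)–bis-hydroxamic acid epoxidation has not been run on a tertiary cyclopropanol or coupled to a ring expansion; the cyclopropanolate binds Hf next to the η2-alkylperoxide, the chiral ligand lets oxygen reach only one face of the neighbouring (Z)-alkene to give the (2R,3R)-epoxide 24, and the Lewis-acidic Hf then opens the epoxide at its tertiary carbon while the antiperiplanar cyclopropane C–C bond migrates with inversion (semipinacol 1,2-shift, ring expansion), so the (2S)-quaternary carbon and the (R)-carbinol of 25 both follow from one epoxide face, while the isolated alkenes, the furan and the silylated alcohol carry no directing hydroxyl and stay untouched; closest known reaction types are the Hf–bis-hydroxamic acid epoxidation of tertiary allylic alcohols and the tandem Ti–tartrate epoxidation/ring expansion of cyclopropylidene alcohols.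

**Step 10**
Reactants: 25 (2S)-2-[(1R,4S,5E,8E)-11-(furan-3-yl)-1-hydroxy-4,8-dimethyl-4-[(trimethylsilyl)oxy]undeca-5,8-dien-1-yl]-2-methylcyclobutan-1-one
Product: 27 (5S)-5-[(1R,4S,5E,8E)-11-(furan-3-yl)-1,4-dihydroxy-4,8-dimethylundeca-5,8-dien-1-yl]-5-methyloxolan-2-one, via silylated lactone 26 (not isolated)
Conditions: 30 % aq H2O2 (3 eq), K2CO3 (0.3 eq), MeOH/THF, 0 °C, 30 min; then aq citric acid (pH 3), rt, 1 h
Reagents that add atoms: hydrogen peroxide, OO
Why: Baeyer–Villiger ring expansion by hydroperoxide anion is selective for the strained ketone over alkenes and furan, the quaternary carbon migrates with retention to give the γ-lactone, and mild acid then removes the TMS ether.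

**Compound list**
1 | 3-(chloromethyl)furan | ClCc1ccoc1 | starting material
2 | 2-methyl-2-vinyloxirane (racemic) | C=CC1(C)CO1 | starting material
3 | (furan-3-ylmethyl)magnesium chloride | Cl[Mg]Cc1ccoc1 | intermediate
4 | (2E)-5-(furan-3-yl)-2-methylpent-2-en-1-ol | C/C(=C\CCc1ccoc1)CO | intermediate
5 | 3-[(3E)-5-bromo-4-methylpent-3-en-1-yl]furan | C/C(=C\CCc1ccoc1)CBr | intermediate
6 | ethynylmagnesium bromide | C#C[Mg]Br | starting material
7 | 3-[(3E)-4-methylhept-3-en-6-yn-1-yl]furan | C/C(=C\CCc1ccoc1)CC#C | intermediate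
8 | but-2-yn-1-ol | CC#CCO | starting material
9 | sodium 2,2-bis(2-methoxyethoxy)-3-methyl-2,5-dihydro-1,2-oxaluminol-2-uide (cyclic alkenylalanate, Al cis to CH2O) | CC1=CCO[Al-]1(OCCOC)OCCOC.[Na+] | intermediate
10 | (2Z)-3-iodobut-2-en-1-ol | C/C(I)=C/CO | intermediate
11 | (2Z)-1-bromo-3-iodobut-2-ene | C/C(I)=C/CBr | intermediate
12 | pentane-2,4-dione | CC(=O)CC(C)=O | starting material
13 | 3-[(2Z)-3-iodobut-2-en-1-yl]pentane-2,4-dione | C/C(I)=C/CC(C(C)=O)C(C)=O | intermediate
14 | (5Z)-6-iodohept-5-en-2-one | C/C(I)=C/CCC(C)=O | intermediate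
15 | chlorobis(cyclopentadienyl)[(1E,4E)-7-(furan-3-yl)-4-methylhepta-1,4-dien-1-yl]zirconium | C/C(=C\CCc1ccoc1)C/C=C/[Zr](Cl)(C1C=CC=C1)C1C=CC=C1 | intermediate
16 | [(1E,4E)-7-(furan-3-yl)-4-methylhepta-1,4-dien-1-yl](methyl)zinc | C/C(=C\CCc1ccoc1)C/C=C/[Zn]C | intermediate
17 | (2Z,6S,7E,10E)-13-(furan-3-yl)-2-iodo-6,10-dimethyltrideca-2,7,10-trien-6-ol | C/C(=C\CCc1ccoc1)C/C=C/[C@@](C)(O)CC/C=C(/C)I | intermediate
18 | 1-ethoxycyclopropan-1-ol | CCOC1(O)CC1 | starting material
19 | {[(2Z,6S,7E,10E)-13-(furan-3-yl)-2-iodo-6,10-dimethyltrideca-2,7,10-trien-6-yl]oxy}trimethylsilane | C/C(=C\CCc1ccoc1)C/C=C/[C@@](C)(O[Si](C)(C)C)CC/C=C(/C)I | intermediate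
20 | [(2E,6S,7E,10E)-13-(furan-3-yl)-6,10-dimethyl-6-[(trimethylsilyl)oxy]trideca-2,7,10-trien-2-yl]lithium (Li cis to C-4, geometry of 19 retained) | C/C(=C\CCc1ccoc1)C/C=C/[C@@](C)(O[Si](C)(C)C)CC/C=C(/C)[Li] | intermediate
21 | bromomagnesium 1-ethoxycyclopropan-1-olate | CCOC1(CC1)O[Mg]Br | intermediate
22 | cyclopropanone | O=C1CC1 | intermediate
23 | 1-[(2Z,6S,7E,10E)-13-(furan-3-yl)-6,10-dimethyl-6-[(trimethylsilyl)oxy]trideca-2,7,10-trien-2-yl]cyclopropan-1-ol | C/C(=C\CCc1ccoc1)C/C=C/[C@@](C)(O[Si](C)(C)C)CC/C=C(/C)C1(O)CC1 | intermediate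
24 | 1-[(2R,3R)-3-[(3S,4E,7E)-10-(furan-3-yl)-3,7-dimethyl-3-[(trimethylsilyl)oxy]deca-4,7-dien-1-yl]-2-methyloxiran-2-yl]cyclopropan-1-ol | C/C(=C\CCc1ccoc1)C/C=C/[C@@](C)(O[Si](C)(C)C)CC[C@H]2O[C@@]2(C)C3(O)CC3 | intermediate
25 | (2S)-2-[(1R,4S,5E,8E)-11-(furan-3-yl)-1-hydroxy-4,8-dimethyl-4-[(trimethylsilyl)oxy]undeca-5,8-dien-1-yl]-2-methylcyclobutan-1-one | C/C(=C\CCc1ccoc1)C/C=C/[C@@](C)(O[Si](C)(C)C)CC[C@@H](O)[C@]2(C)CCC2=O | intermediate
26 | (5S)-5-[(1R,4S,5E,8E)-11-(furan-3-yl)-1-hydroxy-4,8-dimethyl-4-[(trimethylsilyl)oxy]undeca-5,8-dien-1-yl]-5-methyloxolan-2-one | C/C(=C\CCc1ccoc1)C/C=C/[C@@](C)(O[Si](C)(C)C)CC[C@@H](O)[C@]1(C)CCC(=O)O1 | intermediate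
27 | (5S)-5-[(1R,4S,5E,8E)-11-(furan-3-yl)-1,4-dihydroxy-4,8-dimethylundeca-5,8-dien-1-yl]-5-methyloxolan-2-one (CNP0151262.1) | C/C(=C\CCc1ccoc1)C/C=C/[C@@](C)(O)CC[C@@H](O)[C@]1(C)CCC(=O)O1 | target

**Step count and risks**
Total steps: 10. Longest linear sequence: 7 (steps 4–10; the branch through steps 1–3 joins at step 7 and is equally long).

Three steps most likely to fail:

(i) Step 9, the proposed new step. The catalyst–substrate pair is untested: facial selectivity on a (Z)-trisubstituted cyclopropanol alkene may be low, or the epoxide may ionise before the shift and erode the C-4/C-5 relationship. The fallback uses only known chemistry and sets out from 14. Ketalisation (ethylene glycol, PPTS, benzene, reflux) gives 2-[(3Z)-4-iodopent-3-en-1-yl]-2-methyl-1,3-dioxolane F1. t-BuLi and then 21, as in step 8, give 1-[(2Z)-5-(2-methyl-1,3-dioxolan-2-yl)pent-2-en-2-yl]cyclopropan-1-ol F2, in which this is the only alkene. Shi epoxidation (fructose-derived ketone catalyst of the antipodal series that gives the (2R,3R)-epoxide, Oxone, K2CO3 buffer, MeCN/dimethoxymethane/water, 0 °C) gives 1-[(2R,3R)-2-methyl-3-[2-(2-methyl-1,3-dioxolan-2-yl)ethyl]oxiran-2-yl]cyclopropan-1-ol F3. A mild Lewis acid (MgBr2·OEt2, CH2Cl2, −40 °C) effects the stereospecific ring expansion to (2S)-2-[(1R)-1-hydroxy-3-(2-methyl-1,3-dioxolan-2-yl)propyl]-2-methylcyclobutan-1-one F4. H2O2/K2CO3 as in step 10 gives (5S)-5-[(1R)-1-hydroxy-3-(2-methyl-1,3-dioxolan-2-yl)propyl]-5-methyloxolan-2-one F5, and PPTS in wet acetone frees the ketone (5S)-5-[(1R)-1-hydroxy-4-oxopentyl]-5-methyloxolan-2-one F6. Addition of alkenylzinc 16 to F6 under the catalyst of step 7 (one extra equivalent for the free hydroxyl) then comes back to the route at 27.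

(ii) Step 7. Unbranched dialkyl methyl ketones lie at the margin of the documented scope of this catalytic alkenylation, so the enantiomer ratio of 17 may be only moderate. Because step 9 is catalyst-controlled, any (6R)-17 ends as a diastereomer of 27 that chromatography can remove, so the optical purity of 27 exceeds that of 17. If the ratio is still too low, the fallback sets out from 14 and 16: addition without the chiral ligand gives rac-(2Z,7E,10E)-13-(furan-3-yl)-2-iodo-6,10-dimethyltrideca-2,7,10-trien-6-ol F7, which is resolved by preparative chiral SFC, and the (S)-enantiomer comes back to the route at 17.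

(iii) Step 8. The hindered α-methyl alkenyl metal is the limiting partner in the addition to the cyclopropanone equivalent, and the alkenyllithium can metalate the furan on warming. The fallback sets out from 17, taken to alkenyllithium 20 as in step 8. Addition of 20 to 1,3-dichloroacetone (THF, −78 °C) gives (3Z,7S,8E,11E)-1-chloro-2-(chloromethyl)-14-(furan-3-yl)-3,7,11-trimethyl-7-[(trimethylsilyl)oxy]tetradeca-3,8,11-trien-2-ol F8. Reductive 1,3-cyclisation with EtMgBr (4 eq) and catalytic FeCl3 in Et2O then gives the cyclopropanol and comes back to the route at 23.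

**Further compounds**
F1 | step 9 | 2-[(3Z)-4-iodopent-3-en-1-yl]-2-methyl-1,3-dioxolane | C/C(I)=C/CCC1(C)OCCO1
F2 | step 9 | 1-[(2Z)-5-(2-methyl-1,3-dioxolan-2-yl)pent-2-en-2-yl]cyclopropan-1-ol | C/C(=C/CCC1(C)OCCO1)C2(O)CC2
F3 | step 9 | 1-[(2R,3R)-2-methyl-3-[2-(2-methyl-1,3-dioxolan-2-yl)ethyl]oxiran-2-yl]cyclopropan-1-ol | CC1(CC[C@H]2O[C@@]2(C)C3(O)CC3)OCCO1
F4 | step 9 | (2S)-2-[(1R)-1-hydroxy-3-(2-methyl-1,3-dioxolan-2-yl)propyl]-2-methylcyclobutan-1-one | CC1(CC[C@@H](O)[C@]2(C)CCC2=O)OCCO1
F5 | step 9 | (5S)-5-[(1R)-1-hydroxy-3-(2-methyl-1,3-dioxolan-2-yl)propyl]-5-methyloxolan-2-one | CC1(CC[C@@H](O)[C@]2(C)CCC(=O)O2)OCCO1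
F6 | step 9 | (5S)-5-[(1R)-1-hydroxy-4-oxopentyl]-5-methyloxolan-2-one | CC(=O)CC[C@@H](O)[C@]1(C)CCC(=O)O1
F7 | step 7 | rac-(2Z,7E,10E)-13-(furan-3-yl)-2-iodo-6,10-dimethyltrideca-2,7,10-trien-6-ol | C/C(=C\CCc1ccoc1)C/C=C/C(C)(O)CC/C=C(/C)I
F8 | step 8 | (3Z,7S,8E,11E)-1-chloro-2-(chloromethyl)-14-(furan-3-yl)-3,7,11-trimethyl-7-[(trimethylsilyl)oxy]tetradeca-3,8,11-trien-2-ol | C/C(=C\CCc1ccoc1)C/C=C/[C@@](C)(O[Si](C)(C)C)CC/C=C(/C)C(O)(CCl)CCl
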